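**Strategy.** Both halves of the target are the same (1S,4R)-8-oxygenated calamenene (tetralin numbering: Me on C1, iPr on C4, O on C8), so the C7–C5' biaryl bond is cut (Suzuki–Miyaura coupling) to one monomer. Its saturated ring is read as an aryl ketone carbon C1 plus a CH2–CH(iPr) unit: Mn(OAc)3 oxidative radical annulation of 2'-methoxy-4'-methylacetophenone with 3-methylbut-1-ene forges C2–C3 and C4–C4a in one operation and gives the 4-isopropyl-1-tetralone. The step exploits the single free ortho carbon C4a beside the acyl-bearing C8a and the polarity match between the α-keto radical at C2 and the C3=C4 alkene. The racemic C4 centre is resolved by catalyst-controlled transfer hydrogenation; C1 is then methylated trans.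

Key step: step 1

Assumption: the SMILES fixes four stereocentres but no sense for the hindered C7–C5' axis; the route controls the four centres and takes the axis as it forms.

Numbering used throughout: C1 carries the methyl group, C4 the isopropyl group, C6 the aryl methyl, C8 the oxygen; C4a and C8a are the ring-fusion carbons; primed locants belong to the half that comes from bromide 7.

Step 1
Reactants: 1 1-(2-methoxy-4-methylphenyl)ethan-1-one; 2 3-methylbut-1-ene
Product: 3 rac-4-isopropyl-8-methoxy-6-methyl-3,4-dihydronaphthalen-1(2H)-one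
Conditions: Mn(OAc)3·2H2O (2.2 equiv), KOAc, AcOH, 80 °C, sealed tube; 1 in excess (recovered)
Reagents that add atoms: none
Why: Mn(OAc)3 enolizes 1 and oxidizes the enolate by one electron to the electrophilic α-keto radical at C2, which adds to the CH2 terminus of the electron-rich alkene 2 (bond C2–C3); the secondary alkyl radical at C4 then attacks C4a, the ring carbon ortho to the acyl group (bond C4–C4a), and a second equivalent of Mn(OAc)3 oxidizes the cyclohexadienyl radical, which loses a proton and rearomatizes. The closest known reaction type is exactly this one, the trivalent-manganese oxidative free-radical annulation of aryl methyl ketones with terminal alkenes to α-tetralones. The six-membered ring closes by ortho attack of the C4 radical on the arene (formally 6-exo-trig onto the C4a=C5 bond), a homolytic aromatic substitution. The new C4 stereocentre has no controlling element and forms as a racemate that step 2 resolves. The step needs regioselective addition (polarity matching and the monosubstituted alkene put the radical on C4), a single site of closure (C8 carries OMe, so C4a is the only open ortho carbon) and an adduct radical that lives long enough to cyclize (no copper salt is added, and secondary alkyl radicals are not oxidized by Mn(OAc)3).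

Step 2
Reactants: 3 rac-4-isopropyl-8-methoxy-6-methyl-3,4-dihydronaphthalen-1(2H)-one
Product: 4 (1S,4R)-4-isopropyl-8-methoxy-6-methyl-1,2,3,4-tetrahydronaphthalen-1-ol (trans alcohol)
Conditions: RuCl(p-cymene)[(S,S)-TsDPEN] (1 mol%), HCO2H/Et3N (5:2), 40 °C; then chromatography on silica
Reagents that add atoms: none
Why: Noyori–Ikariya asymmetric transfer hydrogenation should set C1 as S by catalyst control on both enantiomers of 3, so the racemate diverges into the trans (1S,4R) and cis (1S,4S) alcohols, which are diastereomers and should separate on silica; the trans alcohol carries the required 4R centre, and the 4S half of the material leaves the route here.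

Step 3
Reactants: 4 (1S,4R)-4-isopropyl-8-methoxy-6-methyl-1,2,3,4-tetrahydronaphthalen-1-ol
Product: 6 (1S,4R)-4-isopropyl-8-methoxy-1,6-dimethyl-1,2,3,4-tetrahydronaphthalene, via dimethylaluminium alkoxide 5 (not isolated)
Conditions: AlMe3 (4 equiv), CH2Cl2, 0 °C to 40 °C; aqueous work-up
Reagents that add atoms: trimethylaluminium C[Al](C)C
Why: Lewis-acid SN1 methylation of a benzylic alcohol: the aluminium alkoxide ionizes to a C1 cation stabilized by the ortho methoxy and para methyl groups, and methyl should be delivered within the ion pair from the face the oxygen leaves, which is also the face anti to the pseudoaxial C4 isopropyl group, so C1 is set S, trans to C4.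

Step 4
Reactants: 6 (1S,4R)-4-isopropyl-8-methoxy-1,6-dimethyl-1,2,3,4-tetrahydronaphthalene
Product: 7 (1S,4R)-5-bromo-4-isopropyl-8-methoxy-1,6-dimethyl-1,2,3,4-tetrahydronaphthalene
Conditions: NBS (1.05 equiv), MeCN, 0 °C to rt, dark
Reagents that add atoms: N-bromosuccinimide O=C1CCC(=O)N1Br
Why: Electrophilic aromatic bromination should go to C5, the position para to the methoxy group and ortho to the C6 methyl, while the polar solvent and darkness suppress benzylic radical bromination; no stereocentre is touched.

Step 5
Reactants: 6 (1S,4R)-4-isopropyl-8-methoxy-1,6-dimethyl-1,2,3,4-tetrahydronaphthalene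
Product: 10 (1S,4R)-4-isopropyl-8-methoxy-1,6-dimethyl-1,2,3,4-tetrahydronaphthalen-7-ylboronic acid (numbering of 6 kept), via C7 aryllithium 8 (not isolated), via dimethyl arylboronate 9 (not isolated)
Conditions: n-BuLi, TMEDA, Et2O, 0 °C to rt; B(OMe)3, −78 °C to rt; 1 M HCl
Reagents that add atoms: trimethyl borate COB(OC)OC; water O
Why: Directed ortho-metalation: the methoxy group directs n-BuLi/TMEDA to C7, the only ortho C–H (C8a is substituted), and the aryllithium is trapped by trimethyl borate and hydrolysed to the boronic acid, the tertiary benzylic C–H bonds at C1 and C4 being kinetically inert to this base.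

Step 6
Reactants: 7 (1S,4R)-5-bromo-4-isopropyl-8-methoxy-1,6-dimethyl-1,2,3,4-tetrahydronaphthalene; 10 (1S,4R)-4-isopropyl-8-methoxy-1,6-dimethyl-1,2,3,4-tetrahydronaphthalen-7-ylboronic acid
Product: 11 (1S,4R,1'S,4'R)-4,4'-diisopropyl-8,8'-dimethoxy-1,6,1',6'-tetramethyl-1,2,3,4,1',2',3',4'-octahydro-7,5'-binaphthalene
Conditions: Pd(OAc)2 (5 mol%), SPhos (10 mol%), K3PO4, toluene/H2O, 100 °C; 10 in excess
Reagents that add atoms: none
Why: Suzuki–Miyaura cross-coupling: zerovalent palladium formed in situ with the bulky electron-rich biarylphosphine should insert into the C5–Br bond of 7, transmetalate with the boronate of 10 and reductively eliminate the tetra-ortho-substituted C7–C5' bond, which fixes the ortho–para connectivity by the positions of boron and bromine.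

Step 7
Reactants: 11 (1S,4R,1'S,4'R)-4,4'-diisopropyl-8,8'-dimethoxy-1,6,1',6'-tetramethyl-1,2,3,4,1',2',3',4'-octahydro-7,5'-binaphthalene
Product: 13 target CNP0145304.1 (the 8,8'-diol of 11), via bis(dibromoboryl) ether 12 (not isolated)
Conditions: BBr3 (6 equiv), CH2Cl2, −78 °C to rt; H2O
Reagents that add atoms: none
Why: Lewis-acid ether cleavage: BBr3 coordinates each aryl methyl ether, bromide removes the methyl group as bromomethane and aqueous work-up hydrolyses the aryloxyboron species to the two phenols without touching the benzylic stereocentres.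

**Compound list**

1 | 1-(2-methoxy-4-methylphenyl)ethan-1-one | CC(=O)c1ccc(C)cc1OC | starting material
2 | 3-methylbut-1-ene | C=CC(C)C | starting material
3 | rac-4-isopropyl-8-methoxy-6-methyl-3,4-dihydronaphthalen-1(2H)-one (racemate, C4 undefined) | Cc1cc2c(c(OC)c1)C(=O)CCC2C(C)C | intermediate
4 | (1S,4R)-4-isopropyl-8-methoxy-6-methyl-1,2,3,4-tetrahydronaphthalen-1-ol | Cc1cc2c(c(OC)c1)[C@@H](O)CC[C@@H]2C(C)C | intermediate
5 | dimethylaluminium alkoxide of 4 | Cc1cc2c(c(OC)c1)[C@@H](O[Al](C)C)CC[C@@H]2C(C)C | intermediate (not isolated)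
6 | (1S,4R)-4-isopropyl-8-methoxy-1,6-dimethyl-1,2,3,4-tetrahydronaphthalene | Cc1cc2c(c(OC)c1)[C@@H](C)CC[C@@H]2C(C)C | intermediate
7 | (1S,4R)-5-bromo-4-isopropyl-8-methoxy-1,6-dimethyl-1,2,3,4-tetrahydronaphthalene | Cc1c(Br)c2c(c(OC)c1)[C@@H](C)CC[C@@H]2C(C)C | intermediate
8 | C7 aryllithium of 6 | Cc1cc2c(c(OC)c1[Li])[C@@H](C)CC[C@@H]2C(C)C | intermediate (not isolated)
9 | dimethyl arylboronate (C7) of 6 | Cc1cc2c(c(OC)c1B(OC)OC)[C@@H](C)CC[C@@H]2C(C)C | intermediate (not isolated)
10 | (1S,4R)-4-isopropyl-8-methoxy-1,6-dimethyl-1,2,3,4-tetrahydronaphthalen-7-ylboronic acid | Cc1cc2c(c(OC)c1B(O)O)[C@@H](C)CC[C@@H]2C(C)C | intermediate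
11 | (1S,4R,1'S,4'R)-4,4'-diisopropyl-8,8'-dimethoxy-1,6,1',6'-tetramethyl-1,2,3,4,1',2',3',4'-octahydro-7,5'-binaphthalene | Cc1cc2c(c(OC)c1-c1c(C)cc(OC)c3c1[C@@H](C(C)C)CC[C@@H]3C)[C@@H](C)CC[C@@H]2C(C)C | intermediate
12 | bis(dibromoboryl) ether of the target | Cc1cc2c(c(OB(Br)Br)c1-c1c(C)cc(OB(Br)Br)c3c1[C@@H](C(C)C)CC[C@@H]3C)[C@@H](C)CC[C@@H]2C(C)C | intermediate (not isolated)
13 | CNP0145304.1, (1S,4R,1'S,4'R)-4,4'-diisopropyl-1,6,1',6'-tetramethyl-1,2,3,4,1',2',3',4'-octahydro-7,5'-binaphthalene-8,8'-diol | Cc1cc2c(c(O)c1-c1c(C)cc(O)c3c1[C@@H](C(C)C)CC[C@@H]3C)[C@@H](C)CC[C@@H]2C(C)C | target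

**Step count.** Total: 7 steps. Longest linear sequence: 6 steps (1, 2, 3, 4 or 5, 6, 7).

**Steps most likely to fail**

Step 1. Slow enolization of 1 by trivalent manganese may let oxidation of the acetic acid solvent and over-oxidation of the product compete, and the volatile alkene may escape, so conversion could stay low. The fallback replaces the stoichiometric metal oxidant by degenerative xanthate transfer. From 1, CuBr2 (EtOAc/CHCl3, reflux) gives 2-bromo-1-(2-methoxy-4-methylphenyl)ethan-1-one F1. EtOCS2K in acetone gives O-ethyl S-[2-(2-methoxy-4-methylphenyl)-2-oxoethyl] carbonodithioate F2. Peroxide-initiated addition to 2 (catalytic dilauroyl peroxide, 1,2-dichloroethane, reflux, sealed) gives the adduct O-ethyl S-[6-(2-methoxy-4-methylphenyl)-2-methyl-6-oxohexan-3-yl] carbonodithioate F3. Portionwise stoichiometric dilauroyl peroxide then closes the ring at C4a, and the route is rejoined at 3.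

Step 3. Facial selectivity may erode when methyl is transferred to a free benzylic cation, and β-proton loss to the dihydronaphthalene may compete. The fallback uses stereospecific substitution with inversion in place of SN1. From 3, the same transfer hydrogenation with RuCl(p-cymene)[(R,R)-TsDPEN] gives, after separation, the cis alcohol (1R,4R)-4-isopropyl-8-methoxy-6-methyl-1,2,3,4-tetrahydronaphthalen-1-ol F4. NaH and 2-bromoethyl methyl ether (DMF) give (1R,4R)-4-isopropyl-8-methoxy-1-(2-methoxyethoxy)-6-methyl-1,2,3,4-tetrahydronaphthalene F5. Nickel-catalysed Kumada-type coupling with MeMgI (Ni(cod)2, rac-BINAP, toluene, rt) replaces the chelating ether by methyl with inversion at C1 and returns to 6.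

Step 6. Transmetalation and reductive elimination may stall at the tetra-ortho-substituted axis, so that protodeboronation of 10 takes over. The fallback is a biomimetic oxidative phenol coupling without prefunctionalization. From 6, BBr3 (CH2Cl2) gives (1S,4R)-8-hydroxycalamenene, i.e. (5R,8S)-3,8-dimethyl-5-(propan-2-yl)-5,6,7,8-tetrahydronaphthalen-1-ol F6. One-electron oxidation (di-tert-butyl peroxide, chlorobenzene, 140 °C) should couple the ortho carbon C7 of one phenoxyl radical with the para carbon C5 of another. The ortho–para dimer would have to be separated from the ortho–ortho and para–para isomers; it is 13 itself.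

**Further compounds**

F1 | step 1 | 2-bromo-1-(2-methoxy-4-methylphenyl)ethan-1-one | O=C(CBr)c1ccc(C)cc1OC
F2 | step 1 | O-ethyl S-[2-(2-methoxy-4-methylphenyl)-2-oxoethyl] carbonodithioate | CCOC(=S)SCC(=O)c1ccc(C)cc1OC
F3 | step 1 | O-ethyl S-[6-(2-methoxy-4-methylphenyl)-2-methyl-6-oxohexan-3-yl] carbonodithioate (racemic) | CCOC(=S)SC(CCC(=O)c1ccc(C)cc1OC)C(C)C
F4 | step 3 | (1R,4R)-4-isopropyl-8-methoxy-6-methyl-1,2,3,4-tetrahydronaphthalen-1-ol | Cc1cc2c(c(OC)c1)[C@H](O)CC[C@@H]2C(C)C
F5 | step 3 | (1R,4R)-4-isopropyl-8-methoxy-1-(2-methoxyethoxy)-6-methyl-1,2,3,4-tetrahydronaphthalene | Cc1cc2c(c(OC)c1)[C@H](OCCOC)CC[C@@H]2C(C)C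
F6 | step 6 | (5R,8S)-3,8-dimethyl-5-(propan-2-yl)-5,6,7,8-tetrahydronaphthalen-1-ol | Cc1cc2c(c(O)c1)[C@@H](C)CC[C@@H]2C(C)C
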